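The earlier runs and the new flask were generated by integration for substances that don't exist, and the scatter is random.

D and J cannot account for the L charged: at 6.00 d of the amber run they hold 71.8%.

all flasks: L 0.050 M
- amber: Q 0.075 M; the very flask that is asked about, followed so far
- flask: Q 0.0750 M; time 12 d

amber run (percent of the L charged)

| time / d | D / % | J / % |
|---|---|---|
| 0.417 | 61.3 | 9.3 |
| 1.25 | 47.9 | 24.2 |
| 2.00 | 44.2 | 27.8 |
| 3.00 | 43.1 | 28.9 |
| 5.00 | 42.5 | 30.0 |
| 6.00 | 41.8 | 30.0 |

(each reading ± 0.3 percentage points)

- in percentages every species weighs as the L in it: one E counts as two
- the analysis behind the earlier runs scatters by 0.3 percentage points, standard deviation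

1. D at 12 d, in percent of the L charged
2. J at 12 d, in percent of the L charged
3. E at 12 d, in percent of the L charged

The reckoning here supposes that the missing 28.2% is E, and that each E holds one L taken straight from the flask and one that first became D by spending Q. Q left in the amber run then stands near 0.0320 M. Suppose also that L either takes Q or meets D, both ways needing D. The ratio of the first way to the second is then Q over a crossing amount, the Q at which the two run level, and E formed, as a concentration, equals that amount times ln(Q charged / Q left). This gives 0.008292 M, read from readings with their scatter. The selectivity factor at the start is 9.04: the charge of Q over the crossing amount.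

Were Q held at its charge, this number would give E as 19.9%, less than the 28.2% read, so the fall of Q counts too. Nor does the number split D from J; that takes a second reading, J over D, 0.718 at 6.00 d of the amber run. In the amber run D plus J stands at 72.0% at 3.00 d and 71.8% at 6.00 d, so this reckoning holds E near 28.2% at the asked time, with D and J near their last readings.

The forecast gives D 41.6%, J 30.3% and E 28.1%, since “a plateau is expected”.

The flask gives D 42.1%, J 29.9% and E 28.1%.

    D ⇌ J (K = 0.710, k = 0.0262 h⁻¹)
    L + Q + D → 2 D (k = 410 M⁻² h⁻¹)
    L + Q → D (k = 0.142 M⁻¹ h⁻¹)
    L + D → E (k = 3.50 M⁻¹ h⁻¹)

In the flask at 12.0 d, L, the limiting reagent, stands at 0%, while Q stands at 43% of its charge. Multiplied by the selectivity factor, that share puts Q at 3.86 times the crossing amount, more than the crossing amount itself.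

A neighbour flask, the same but with 0.30 M of Q, has the selectivity factor 36.2. Counting the Q spent there as equal to the L charged, the same logarithm gives E near 6.05%. That neighbour flask gives E at 5.82%.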